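## Structural features

The target 27 is a C25 lactone in which a bicyclo[2.2.2]oct-5-en-2-one shares its C5–C10 bond with a cyclohexane, ring B (C5–C6–C7–C8–C9–C10). In the bicycle, C1 is the ketone carbon, C2 the bridgehead CH, C3=C4 the alkene with the methyl on C4, C5 the quaternary bridgehead, C10 the methyl-bearing quaternary carbon, and C1'H2–C2'H the saturated bridge. Ring B is trans-fused across C6–C7 to an α-methyl-γ-butyrolactone (oxygen on C6, methyl on C11, carbonyl C12), and C2' carries a 6-methylhepta-1,5-dien-2-yl chain. There are seven stereocentres: C5 and C10 are vicinal quaternary carbons, C5–C6–C7–C11 form an unbroken row, and C2' stands next to the bridgehead C2. Fragile groups are the β,γ-unsaturated ketone, the lactone with its epimerisable C11, and the 1,1-disubstituted and trisubstituted side-chain alkenes, which rule out protic acid, electrophilic oxidants and hydrogenation. The real difficulty is the congested C5–C10 bond, where two rings meet, together with the control of C2' relative to the lactone half. The key step exploits the fact that the ketone bridge C1–C10 spans C2 and C5 while C10 is already tied to C5 through ring B. A C10=C1 unit held on the C6–C9 tether can therefore add across a C5=C4–C3=C2 cyclohexadiene and close ring B and the bicyclooctene in one event, the C3=C4 alkene being the footprint of the diene.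

## Logic of the disconnections

27 is traced to 26 and then to 25 by exchanging the C1 carbonyl oxygen for a C1–B bond. No skeletal bond is cut. The reason is that a C1=C10 ketene cannot serve as the 2π partner, whereas a boron-substituted alkene can and is converted to the ketone afterwards. The forward steps must oxidise C–B and then CH–OH without touching the lactone, C11 or the three alkenes.

In 25 the bonds C5–C10 and C2–C1 are cut together, a retro-[4+2] across C3=C4. This removes ring B and the bicyclooctene at once, clears four stereocentres (C1, C2, C5, C10) and leads to 24, where the tether C6–C9 and the trans-lactone are already in place. Forward, the cycloaddition must take the diene face anti to the C2' substituent, place C9 under the C1'–C2' bridge, and outrun hydrogen shifts in the diene.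

In 24 the lactone C12–O bond and the C6–H bond are cut, which leads through 23 to the γ-keto ester 22. C6 becomes sp2, so its configuration can be set by hydride addition under control of C7. A carbon nucleophile adding to the α-branched aldehyde would, by the Felkin–Anh model, favour the C6 epimer that closes to the cis-lactone. The demand is a 1,2-selective reduction of a dienone and a ring closure without acid, because the C6 carbinol is doubly allylic.

22 is cut through 21 at C5–C6 into 7 and 19. This is the most convergent bond: it separates the ring that carries C2' from the chain that carries C7, C11 and the boronate. The forward coupling must join a hindered dienyl electrophile to an enolisable aldehyde without touching the ester or the C–B bond. The carbinol configuration need not be controlled, since it is oxidised.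

7 is traced to 6 by cutting the C5–O sulfonate bond, then to 4 and 5 at the CH=C(CH3)2 alkene, to 2 and 3 at the allylic CH2–CH2 bond, and to 1 at the C–Cl bond. The chiral-pool ketone 1 supplies C2' and all six ring carbons. Forward, the chlorination must pick the isopropenyl group, and the enol sulfonate must form on the γ side so that the diene is C5=C4–C3=C2.

19 is traced through 18 to 17, and 17 is cut at C7–C11 into 13 and 15. One enolate alkylation then sets both centres, C7 by the auxiliary and C11 by inversion of a lactate-derived sulfonate. The demand is a clean substitution at a secondary carbon and an auxiliary removal that spares the tert-butyl ester.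

13 is cut at the imide N–C6 bond into 10 and 11. 10 is cut at C10–CH3 and C1–B back to the terminal alkyne 8, and 15 comes from 14. The syn addition of methyl and metal across the alkyne must place the metal on the terminal carbon so that boron ends cis to the methyl.

## Other disconnections considered

Alternative 1: The cut is C5–C6 of ring B in a bicyclic model. Forward, a chiral triazolylidene carbene would turn the aldehyde of 2-methyl-2-(4-oxobutyl)cyclohexane-1,3-dione A1 into an acyl-anion equivalent that adds to one of the two enantiotopic ring ketones and gives the cis-fused hydroxy diketone A2.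
- In its favour: C10 would be created catalytically and enantioselectively from an achiral dione, and oxygen would sit on C1, C5 and C6. On independence from the chiral pool and access to either enantiomer this alternative is the better of the two; on mildness of conditions it is the equal of the chosen plan.
- Against it here: A2 holds only eleven of the twenty-five carbons. C5 is a carbinol and not a carbon-substituted quaternary centre, so the hardest bond of the target is left unmade. The C4 methyl, the C3=C4 alkene, the C7 substituent, the lactone and the whole C1'–C2' bridge with its side chain would still have to be added, and the two ketones of A2 would have to be told apart.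
- Comparison: structurally it solves C10 alone, where the chosen cycloaddition sets C2, C5 and C10 together. Mechanistically it is a polar, catalyst-controlled addition against a substrate-controlled pericyclic step. In step economy it is expected to be clearly worse, because three separate stereochemical problems (C6/C7/C11, C2', C5/C2) would remain after the key step.

Alternative 2: The cut is C5–C10 of the decalin. Forward, BF3·OEt2 would open the (4E)-1,10-epoxygermacr-4-en-12,6-olide A3 at tertiary C10 while the C4=C5 alkene attacks across the ring, and proton loss would give 1β-hydroxyeudesm-3-en-12,6α-olide A4.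
- In its favour: one step would build the trans-decalin with C10 quaternary, oxygen on C1 and the intact trans-lactone. The configuration would follow from the conformation of the ten-membered ring, and the C5–C10 bond formed is the same one the chosen plan forms. On placing the C1 oxygen and on stereospecificity at C10 this alternative is the equal of the chosen plan. If A3 could be taken by semisynthesis from a natural ten-membered lactone, it would be the better in step count up to A4.
- Against it here: a de novo route to A3 needs a long macrocycle synthesis. Proton loss after cyclisation can occur toward more than one carbon. A4 carries hydrogen on C5, so the C5 quaternary centre and the bicyclooctenone would still have to come from oxidation to a dienone and an untethered cycloaddition of the kind discussed under Alternative 3.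
- Comparison: the cationic cyclisation is stereospecific but leaves C2, C5 and C2' to a later intermolecular step, whereas the chosen plan takes C2' from the chiral pool and sets C2, C5 and C10 in one tethered step.

Alternative 3: The cut is C1–C10 of a cyclohexa-2,4-dienone. Forward, heating or irradiating the 4-methyl-4-cyclohexenylcyclobut-2-enone A5 would open the four-membered ring to a dienylketene, whose 6π electrocyclisation forms C1–C10 and gives the 1-oxoeudesma-2,4-dien-12,6-olide A6. The bicyclooctenone would then come from an intermolecular [4+2] of A6 with myrcene A7.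
- In its favour: the ketone arrives at C1 without a mask, ring A forms in a neutral, atom-economic pericyclic step, and the last union uses a cheap C10 partner. On redox economy and on step count as written on paper this alternative is the better; in being pericyclic and reagent-free it is the equal of the chosen plan.
- Against it here: C10 would be set during the electrocyclisation with only remote guidance from C6 and C7. A5 needs a quaternary cyclobutenone carbon attached to a tetrasubstituted alkene. The final cycloaddition would have to control regiochemistry (C1' to C5), endo or exo placement (C2'), π-face and periselectivity without a tether, since A7 is itself a 1,3-diene and A6 can dimerise.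
- Comparison: four of the seven stereocentres would rest on one untethered step, whereas the chosen plan fixes C2' beforehand and lets the tether and the trans-lactone direct C2, C5 and C10.

Key step: step 14

Assumptions and remarks on the chemistry:
- Atom labels C1–C12, C1' and C2' are those defined under "Structural features".
- Compounds 3, 5, 11 and 14 are taken as commercial.
- A centre-by-centre comparison shows that 24, 25 and 27 share the configuration at C2', C6, C7 and C11, and that the E boronate of 24 maps onto the C1/C10 relationship of 25. The structures of the key step therefore need no correction.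
- The one change to the design of the precursor concerns C6: direct carbonyl addition would set it with the wrong sense, so it is set by ketone reduction (steps 11 to 13).

## Route

Step 1
Reactants: 1 (S)-(+)-carvone
Product: 2 (5S)-5-(3-chloroprop-1-en-2-yl)-2-methylcyclohex-2-en-1-one
Conditions: Ca(OCl)2, solid CO2, CH2Cl2/H2O, 0 °C
Reagents that add atoms: calcium hypochlorite, [Ca+2].[O-]Cl.[O-]Cl
Why: Ene-type allylic chlorination by HOCl released in the flask; the electron-rich 1,1-disubstituted alkene reacts with transposition of the double bond onto the former methyl, the electron-poor enone is inert, and the stereocentre is not involved.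

Step 2
Reactants: 2 (5S)-5-(3-chloroprop-1-en-2-yl)-2-methylcyclohex-2-en-1-one; 3 allylboronic acid pinacol ester
Product: 4 (5S)-5-(hexa-1,5-dien-2-yl)-2-methylcyclohex-2-en-1-one
Conditions: Pd2(dba)3 (2.5 mol %), PPh3 (10 mol %), CsF, THF, 60 °C
Reagents that add atoms: none
Why: Palladium-catalysed allyl–allyl cross-coupling of the Suzuki–Miyaura type; both allyl units have equivalent termini, so only one constitution can form, and the boronate is too weak an allylating agent to attack the conjugated ketone.

Step 3
Reactants: 4 (5S)-5-(hexa-1,5-dien-2-yl)-2-methylcyclohex-2-en-1-one; 5 2-methylbut-2-ene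
Product: 6 (5S)-2-methyl-5-(6-methylhepta-1,5-dien-2-yl)cyclohex-2-en-1-one
Conditions: second-generation Grubbs catalyst RuCl2(=CHPh)(PCy3)(H2IMes) (3 mol %), 2-methylbut-2-ene/CH2Cl2, 40 °C
Reagents that add atoms: none
Why: Olefin cross-metathesis; only the monosubstituted alkene engages, the 1,1-disubstituted alkene and the enone being too hindered or too electron-poor, and the isopropylidene end resists further exchange.

Step 4
Reactants: 6 (5S)-2-methyl-5-(6-methylhepta-1,5-dien-2-yl)cyclohex-2-en-1-one
Product: 7 (5R)-2-methyl-5-(6-methylhepta-1,5-dien-2-yl)cyclohexa-1,3-dien-1-yl trifluoromethanesulfonate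
Conditions: Tf2O, 2,6-di-tert-butyl-4-methylpyridine, CH2Cl2, 0 °C to rt
Reagents that add atoms: trifluoromethanesulfonic anhydride, O=S(=O)(OS(=O)(=O)C(F)(F)F)C(F)(F)F
Why: Thermodynamic dienol triflation: O-sulfonylation gives an allyl cation that loses the γ-proton from the ring CH2 next to the stereocentre, giving the linearly conjugated diene C5=C4–C3=C2; the hindered base buffers acid and the stereocentre (now R by a change of priorities only) is untouched.

Step 5
Reactants: 8 hex-5-ynoic acid
Product: 10 (E)-5-methyl-6-(4,4,5,5-tetramethyl-1,3,2-dioxaborolan-2-yl)hex-5-enoic acid, via alkenyldimethylalane 9 (not isolated)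
Conditions: Me3Al (3.5 equiv), Cp2ZrCl2 (0.25 equiv), CH2Cl2, 0 °C to rt; then i-PrOBpin, 0 °C to rt; cold aq. citric acid
Reagents that add atoms: trimethylaluminium, C[Al](C)C; 2-isopropoxy-4,4,5,5-tetramethyl-1,3,2-dioxaborolane, CC(C)OB1OC(C)(C)C(C)(C)O1
Why: Negishi carboalumination adds CH3 and Al syn across the alkyne with Al on the terminal carbon, the acid being masked as its aluminium carboxylate; exchange of Al for boron with retention gives the E boronate (B cis to CH3).

Step 6
Reactants: 10 (E)-5-methyl-6-(4,4,5,5-tetramethyl-1,3,2-dioxaborolan-2-yl)hex-5-enoic acid; 11 (R)-4-benzyloxazolidin-2-one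
Product: 13 (R)-4-benzyl-3-[(E)-5-methyl-6-(4,4,5,5-tetramethyl-1,3,2-dioxaborolan-2-yl)hex-5-enoyl]oxazolidin-2-one, via mixed pivalic anhydride 12 (not isolated)
Conditions: t-BuCOCl, Et3N, THF, −20 °C; then 11, LiCl, rt
Reagents that add atoms: none
Why: N-Acylation of the oxazolidinone through the mixed anhydride under LiCl/Et3N activation; no alkyllithium is used, so the boronate is not attacked.

Step 7
Reactants: 14 tert-butyl (S)-lactate
Product: 15 tert-butyl (2S)-2-(trifluoromethylsulfonyloxy)propanoate
Conditions: Tf2O, 2,6-lutidine, CH2Cl2, −78 to 0 °C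
Reagents that add atoms: trifluoromethanesulfonic anhydride, O=S(=O)(OS(=O)(=O)C(F)(F)F)C(F)(F)F
Why: O-Sulfonylation of the secondary alcohol with retention at carbon; the triflate is the leaving group that allows substitution at a secondary α-ester carbon and is used at once.

Step 8
Reactants: 13 (R)-4-benzyl-3-[(E)-5-methyl-6-(4,4,5,5-tetramethyl-1,3,2-dioxaborolan-2-yl)hex-5-enoyl]oxazolidin-2-one; 15 tert-butyl (2S)-2-(trifluoromethylsulfonyloxy)propanoate
Product: 17 tert-butyl (2S,3S,6E)-3-[(4R)-4-benzyl-2-oxooxazolidine-3-carbonyl]-2,6-dimethyl-7-(4,4,5,5-tetramethyl-1,3,2-dioxaborolan-2-yl)hept-6-enoate, via sodium Z-enolate 16 (not isolated)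
Conditions: NaN(SiMe3)2, THF, −78 °C; then 15, −78 to −40 °C
Reagents that add atoms: none
Why: Evans alkylation: the chelated Z-enolate is attacked on the face opposite the benzyl group, which sets C7 (S); displacement of triflate with inversion at the lactate carbon sets C11 (S).

Step 9
Reactants: 17 tert-butyl (2S,3S,6E)-3-[(4R)-4-benzyl-2-oxooxazolidine-3-carbonyl]-2,6-dimethyl-7-(4,4,5,5-tetramethyl-1,3,2-dioxaborolan-2-yl)hept-6-enoate
Product: 18 tert-butyl (2S,3S,6E)-3-(hydroxymethyl)-2,6-dimethyl-7-(4,4,5,5-tetramethyl-1,3,2-dioxaborolan-2-yl)hept-6-enoate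
Conditions: LiBH4, MeOH (1 equiv), THF, 0 °C
Reagents that add atoms: none
Why: Reductive cleavage of the N-acyl oxazolidinone at the exocyclic carbonyl; the hindered tert-butyl ester is not reduced and does not lactonise under these neutral conditions, and neither stereocentre is touched.

Step 10
Reactants: 18 tert-butyl (2S,3S,6E)-3-(hydroxymethyl)-2,6-dimethyl-7-(4,4,5,5-tetramethyl-1,3,2-dioxaborolan-2-yl)hept-6-enoate
Product: 19 tert-butyl (2S,3S,6E)-3-formyl-2,6-dimethyl-7-(4,4,5,5-tetramethyl-1,3,2-dioxaborolan-2-yl)hept-6-enoate
Conditions: Dess–Martin periodinane, NaHCO3, CH2Cl2, 0 °C to rt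
Reagents that add atoms: none
Why: Dess–Martin oxidation of the primary alcohol under buffered, non-basic conditions that should keep the α-stereocentre C7 and the C–B bond intact; the aldehyde is used without storage.

Step 11
Reactants: 7 (5R)-2-methyl-5-(6-methylhepta-1,5-dien-2-yl)cyclohexa-1,3-dien-1-yl trifluoromethanesulfonate; 19 tert-butyl (2S,3S,6E)-3-formyl-2,6-dimethyl-7-(4,4,5,5-tetramethyl-1,3,2-dioxaborolan-2-yl)hept-6-enoate
Product: 21 tert-butyl (2S,3S,6E)-3-{hydroxy[(5R)-2-methyl-5-(6-methylhepta-1,5-dien-2-yl)cyclohexa-1,3-dien-1-yl]methyl}-2,6-dimethyl-7-(4,4,5,5-tetramethyl-1,3,2-dioxaborolan-2-yl)hept-6-enoate as both carbinol epimers, via dienylchromium dichloride 20 (not isolated)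
Conditions: CrCl2 (4 equiv), NiCl2 (2 mol %), degassed DMF, rt
Reagents that add atoms: none
Why: Nozaki–Hiyama–Kishi coupling: zerovalent nickel inserts into the C–OTf bond, the dienyl group passes to trivalent chromium and adds to the aldehyde to form C5–C6, while the ester and the alkenylboronate are inert to the non-basic organochromium. The carbinol centre is expected to favour the unwanted 6R sense (Felkin–Anh) and is erased in step 12; the tert-butyl ester keeps the adduct from lactonising.

Step 12
Reactants: 21 tert-butyl (2S,3S,6E)-3-{hydroxy[(5R)-2-methyl-5-(6-methylhepta-1,5-dien-2-yl)cyclohexa-1,3-dien-1-yl]methyl}-2,6-dimethyl-7-(4,4,5,5-tetramethyl-1,3,2-dioxaborolan-2-yl)hept-6-enoate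
Product: 22 tert-butyl (2S,3S,6E)-2,6-dimethyl-3-{[(5R)-2-methyl-5-(6-methylhepta-1,5-dien-2-yl)cyclohexa-1,3-dien-1-yl]carbonyl}-7-(4,4,5,5-tetramethyl-1,3,2-dioxaborolan-2-yl)hept-6-enoate
Conditions: Dess–Martin periodinane, NaHCO3, CH2Cl2, 0 °C
Reagents that add atoms: none
Why: Dess–Martin oxidation of the doubly allylic alcohol converges both epimers on one dienyl ketone; the buffered medium avoids ionisation of the carbinol and enolisation toward C7 or C2'.

Step 13
Reactants: 22 tert-butyl (2S,3S,6E)-2,6-dimethyl-3-{[(5R)-2-methyl-5-(6-methylhepta-1,5-dien-2-yl)cyclohexa-1,3-dien-1-yl]carbonyl}-7-(4,4,5,5-tetramethyl-1,3,2-dioxaborolan-2-yl)hept-6-enoate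
Product: 24 (3S,4S,5S)-3-methyl-4-[(E)-3-methyl-4-(4,4,5,5-tetramethyl-1,3,2-dioxaborolan-2-yl)but-3-enyl]-5-[(5R)-2-methyl-5-(6-methylhepta-1,5-dien-2-yl)cyclohexa-1,3-dien-1-yl]dihydrofuran-2(3H)-one, via hydroxy ester 23 (not isolated)
Conditions: NaBH4, CeCl3·7H2O, MeOH/THF, −78 °C; then NaH (1.1 equiv), THF, 0 °C to rt
Reagents that add atoms: none
Why: Luche 1,2-reduction of the dienone; under Felkin–Anh control hydride enters anti to the branched C11 substituent on C7 and sets C6 (S), the epimer that closes to the trans-lactone. The sodium alkoxide then displaces tert-butoxide in a 5-exo-trig transesterification, and C11 already holds the more stable arrangement trans to C8, so base cannot degrade it.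

Step 14
Reactants: 24 (3S,4S,5S)-3-methyl-4-[(E)-3-methyl-4-(4,4,5,5-tetramethyl-1,3,2-dioxaborolan-2-yl)but-3-enyl]-5-[(5R)-2-methyl-5-(6-methylhepta-1,5-dien-2-yl)cyclohexa-1,3-dien-1-yl]dihydrofuran-2(3H)-one
Product: 25 C1-pinacolboryl tetracycle (skeleton and all carbon stereocentres of 27; C1 carries H and the boryl group cis to the C10 methyl on the side of the C3=C4 bridge)
Conditions: BHT (cat.), degassed toluene (0.01 M), 170 °C, sealed vessel
Reagents that add atoms: none
Why: A thermal, concerted and suprafacial [4+2] joins the diene C5=C4–C3=C2 to the alkenylboronate C10=C1, forming C5–C10 and C2–C1; the vacant orbital on boron lowers the dienophile LUMO only modestly, so intramolecularity carries the reaction. The closest known reaction type is the intramolecular Diels–Alder reaction of alkenylboronic esters used as ketene equivalents, with the tether attached to a diene terminus. Ring B closes as the six-membered tether ring (C5, C6, C7, C8, C9, C10) through a chair-like array with the C6–O and C7–C11 bonds equatorial, and the bicyclo[2.2.2]octene closes by 1,4-bridging of the cyclohexadiene at C5 and C2 with the C10–C1 unit. C5 and C2 are fixed by the diene face, the dienophile arriving anti to the C2' side chain, which shields its own face. C10 is fixed by the tether orientation: C9 lies toward the C1'–C2' bridge and the methyl toward C3=C4, because on this face the other orientation would force the trans-lactone bonds axial. C1 follows from the E geometry of the boronate (boron cis to the C10 methyl) and is of no consequence after oxidation. The step needs diene-face and tether-orientation selectivity, secured by C2' and the trans-lactone acting in the same sense. It also needs a rate advantage over 1,5-hydrogen shifts and over addition of the side-chain alkene, sought through dilution, exclusion of acid and oxygen, and the lowest workable temperature.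

Step 15
Reactants: 25 C1-pinacolboryl tetracycle
Product: 26 C1 alcohol (skeleton and all carbon stereocentres of 27 with a secondary hydroxyl on C1, 1R, cis to the C10 methyl)
Conditions: NaBO3·4H2O, THF/H2O, rt
Reagents that add atoms: sodium perborate (used as the tetrahydrate), [Na+].[Na+].O[B-]1(O)OO[B-](O)(O)OO1
Why: Oxidation of the C–B bond: peroxide adds to boron and C1 migrates to oxygen with retention; the nucleophilic oxidant does not epoxidise the alkenes and the nearly neutral medium spares the lactone and C11.

Step 16
Reactants: 26 C1 alcohol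
Product: 27 target CNP0385704.3
Conditions: Dess–Martin periodinane, NaHCO3, CH2Cl2, rt
Reagents that add atoms: none
Why: Dess–Martin oxidation of the hindered secondary alcohol to the bridging ketone under buffered conditions; the bridgehead C2 cannot enolise, so the β,γ-unsaturated ketone should not isomerise.

## Compound list

1 | (S)-(+)-carvone | CC1=CC[C@@H](CC1=O)C(C)=C | starting material
2 | (5S)-5-(3-chloroprop-1-en-2-yl)-2-methylcyclohex-2-en-1-one | CC1=CC[C@@H](CC1=O)C(=C)CCl | intermediate
3 | allylboronic acid pinacol ester | C=CCB1OC(C)(C)C(C)(C)O1 | starting material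
4 | (5S)-5-(hexa-1,5-dien-2-yl)-2-methylcyclohex-2-en-1-one | CC1=CC[C@@H](CC1=O)C(=C)CCC=C | intermediate
5 | 2-methylbut-2-ene | CC=C(C)C | starting material
6 | (5S)-2-methyl-5-(6-methylhepta-1,5-dien-2-yl)cyclohex-2-en-1-one | CC1=CC[C@@H](CC1=O)C(=C)CCC=C(C)C | intermediate
7 | (5R)-2-methyl-5-(6-methylhepta-1,5-dien-2-yl)cyclohexa-1,3-dien-1-yl trifluoromethanesulfonate | C=C(CCC=C(C)C)[C@@H]1CC(OS(=O)(=O)C(F)(F)F)=C(C)C=C1 | intermediate
8 | hex-5-ynoic acid | C#CCCCC(=O)O | starting material
9 | (E)-alkenyldimethylalane of 5-methylhex-5-enoic acid, as its dimethylaluminium carboxylate (not isolated) | C[Al](C)/C=C(\C)CCCC(=O)O[Al](C)C | intermediate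
10 | (E)-5-methyl-6-(4,4,5,5-tetramethyl-1,3,2-dioxaborolan-2-yl)hex-5-enoic acid | OC(=O)CCC/C(C)=C/B1OC(C)(C)C(C)(C)O1 | intermediate
11 | (R)-4-benzyloxazolidin-2-one | O=C1N[C@H](Cc2ccccc2)CO1 | starting material
12 | mixed pivalic anhydride of 10 (not isolated) | CC(C)(C)C(=O)OC(=O)CCC/C(C)=C/B1OC(C)(C)C(C)(C)O1 | intermediate
13 | (R)-4-benzyl-3-[(E)-5-methyl-6-(4,4,5,5-tetramethyl-1,3,2-dioxaborolan-2-yl)hex-5-enoyl]oxazolidin-2-one | O=C(CCC/C(C)=C/B1OC(C)(C)C(C)(C)O1)N2[C@H](Cc3ccccc3)COC2=O | intermediate
14 | tert-butyl (S)-lactate | C[C@H](O)C(=O)OC(C)(C)C | starting material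
15 | tert-butyl (2S)-2-(trifluoromethylsulfonyloxy)propanoate | C[C@H](OS(=O)(=O)C(F)(F)F)C(=O)OC(C)(C)C | intermediate
16 | sodium Z-enolate of 13 (not isolated) | [Na+].[O-]/C(=C\CC/C(C)=C/B1OC(C)(C)C(C)(C)O1)N2[C@H](Cc3ccccc3)COC2=O | intermediate
17 | tert-butyl (2S,3S,6E)-3-[(4R)-4-benzyl-2-oxooxazolidine-3-carbonyl]-2,6-dimethyl-7-(4,4,5,5-tetramethyl-1,3,2-dioxaborolan-2-yl)hept-6-enoate | O=C([C@@H](CC/C(C)=C/B1OC(C)(C)C(C)(C)O1)[C@H](C)C(=O)OC(C)(C)C)N2[C@H](Cc3ccccc3)COC2=O | intermediate
18 | tert-butyl (2S,3S,6E)-3-(hydroxymethyl)-2,6-dimethyl-7-(4,4,5,5-tetramethyl-1,3,2-dioxaborolan-2-yl)hept-6-enoate | OC[C@@H](CC/C(C)=C/B1OC(C)(C)C(C)(C)O1)[C@H](C)C(=O)OC(C)(C)C | intermediate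
19 | tert-butyl (2S,3S,6E)-3-formyl-2,6-dimethyl-7-(4,4,5,5-tetramethyl-1,3,2-dioxaborolan-2-yl)hept-6-enoate | O=C[C@@H](CC/C(C)=C/B1OC(C)(C)C(C)(C)O1)[C@H](C)C(=O)OC(C)(C)C | intermediate
20 | [(5R)-2-methyl-5-(6-methylhepta-1,5-dien-2-yl)cyclohexa-1,3-dien-1-yl]chromium dichloride (not isolated) | C=C(CCC=C(C)C)[C@@H]1CC([Cr](Cl)Cl)=C(C)C=C1 | intermediate
21 | tert-butyl (2S,3S,6E)-3-{hydroxy[(5R)-2-methyl-5-(6-methylhepta-1,5-dien-2-yl)cyclohexa-1,3-dien-1-yl]methyl}-2,6-dimethyl-7-(4,4,5,5-tetramethyl-1,3,2-dioxaborolan-2-yl)hept-6-enoate, both carbinol epimers | C=C(CCC=C(C)C)[C@@H]1CC(=C(C)C=C1)C(O)[C@@H](CC/C(C)=C/B2OC(C)(C)C(C)(C)O2)[C@H](C)C(=O)OC(C)(C)C | intermediate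
22 | tert-butyl (2S,3S,6E)-2,6-dimethyl-3-{[(5R)-2-methyl-5-(6-methylhepta-1,5-dien-2-yl)cyclohexa-1,3-dien-1-yl]carbonyl}-7-(4,4,5,5-tetramethyl-1,3,2-dioxaborolan-2-yl)hept-6-enoate | C=C(CCC=C(C)C)[C@@H]1CC(=C(C)C=C1)C(=O)[C@@H](CC/C(C)=C/B2OC(C)(C)C(C)(C)O2)[C@H](C)C(=O)OC(C)(C)C | intermediate
23 | (S)-carbinol epimer of 21 (not isolated) | C=C(CCC=C(C)C)[C@@H]1CC(=C(C)C=C1)[C@@H](O)[C@@H](CC/C(C)=C/B2OC(C)(C)C(C)(C)O2)[C@H](C)C(=O)OC(C)(C)C | intermediate
24 | (3S,4S,5S)-3-methyl-4-[(E)-3-methyl-4-(4,4,5,5-tetramethyl-1,3,2-dioxaborolan-2-yl)but-3-enyl]-5-[(5R)-2-methyl-5-(6-methylhepta-1,5-dien-2-yl)cyclohexa-1,3-dien-1-yl]dihydrofuran-2(3H)-one | C=C(CCC=C(C)C)[C@@H]1CC(=C(C)C=C1)[C@H]2OC(=O)[C@@H](C)[C@@H]2CC/C(C)=C/B3OC(C)(C)C(C)(C)O3 | intermediate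
25 | C1-pinacolboryl tetracycle (boron in place of the ketone oxygen, cis to the C10 methyl) | C=C(CCC=C(C)C)[C@@H]1C[C@]23C(C)=C[C@H]1[C@@H](B4OC(C)(C)C(C)(C)O4)[C@]2(C)CC[C@H]1[C@H](C)C(=O)O[C@@H]13 | intermediate
26 | C1 alcohol (1R hydroxyl in place of the ketone) | C=C(CCC=C(C)C)[C@@H]1C[C@]23C(C)=C[C@H]1[C@@H](O)[C@]2(C)CC[C@H]1[C@H](C)C(=O)O[C@@H]13 | intermediate
27 | CNP0385704.3 | C=C(CCC=C(C)C)[C@@H]1C[C@]23C(C)=C[C@H]1C(=O)[C@]2(C)CC[C@H]1[C@H](C)C(=O)O[C@@H]13 | target

## Step count and least certain steps

Total: 16 steps. Longest linear sequence: 11 steps (8 to 27 through steps 5, 6 and 8 to 16). The branch from 1 is 10 steps long.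

Step 14 (key step). The most likely failure is that the weakly activated boronate reacts too slowly at a bond between two fully substituted carbons. Thermal 1,5-hydrogen migration in the cyclohexadiene would then scramble C2' and move the diene, or the trisubstituted side-chain alkene would add to the diene instead. The fallback raises the electrophilicity of the dienophile and not the temperature. It sets out from 24: KHF2 in MeOH/H2O should give the potassium alkenyltrifluoroborate F1; SiCl4 in CH2Cl2/MeCN at −20 °C should convert it into the alkenyldichloroborane F2, a far stronger dienophile expected to cyclise at or below room temperature to the dichloroboryl tetracycle F3. Oxidation in the same flask with NaBO3·4H2O returns to the route at 26.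

Step 4. Proton loss may occur on the wrong side, giving the cross-conjugated dienyl triflate, or traces of acid may drive isomerisation toward an aromatic ring, because the product holds a doubly allylic hydrogen. The fallback generates the dienolate regiospecifically under base. It sets out from 6: TMSCl, NaI and Et3N in MeCN, conditions that equilibrate silyl enol ethers, should give the linearly conjugated trimethylsilyl dienol ether F4. MeLi in THF at 0 °C releases the lithium dienolate F5, which is trapped on oxygen with N-(5-chloropyridin-2-yl)bis(trifluoromethanesulfonyl)imide at −78 °C, returning to the route at 7.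

Step 5. Transfer of the alkenyl group from aluminium to boron may be incomplete in the presence of excess Me3Al and the aluminium carboxylate, leading to protodemetalation on work-up. The fallback separates the two events. It sets out from 8: the same carboalumination is quenched with I2 to give (E)-6-iodo-5-methylhex-5-enoic acid F6, and Miyaura borylation (PdCl2(dppf), B2pin2, KOAc, DMSO, 80 °C) returns to the route at 10.

Step 11. Oxidative addition and transfer to chromium may be slow at the hindered dienyl triflate, so that reduction of the triflate or decay of the sensitive aldehyde competes. The fallback replaces carbonyl addition by an acyl cross-coupling that gives the ketone directly. From 7, Me3SnSnMe3 with Pd(PPh3)4 and LiCl in THF at 60 °C should give the dienyltrimethylstannane F7. From 17, EtSLi in THF at 0 °C should give the S-ethyl thioester F8. Liebeskind–Srogl coupling of F7 with F8 (Pd2(dba)3, tri(2-furyl)phosphine, CuOP(O)Ph2 as the monovalent copper mediator, THF, 50 °C) returns to the route at 22 and bypasses steps 9, 10 and 12.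

Step 13. Facial selectivity in the hydride addition may be poor, because the Felkin–Anh bias rests on the difference between a branched and an unbranched alkyl group on C7; a lesser risk is base-induced loss of configuration at C2' during ring closure. The fallback moves control of C6 from the substrate to a reagent. It sets out from 7 and 19: a catalytic asymmetric Ni/Cr coupling (CrCl2 10 mol %, chiral sulfonamide–oxazoline ligand of the enantiomer that delivers the 6S alcohol, NiCl2·(2,9-dimethyl-1,10-phenanthroline), Mn, Cp2ZrCl2, LiCl, MeCN) should give 23 directly, which is closed with NaH as in the second stage of step 13. It returns to the route at 23 and makes no new compound.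

## Further compounds

F1 | step 14 | potassium (E)-alkenyltrifluoroborate corresponding to 24 | C=C(CCC=C(C)C)[C@@H]1CC(=C(C)C=C1)[C@H]2OC(=O)[C@@H](C)[C@@H]2CC/C(C)=C/[B-](F)(F)F.[K+]
F2 | step 14 | (E)-alkenyldichloroborane corresponding to 24 | C=C(CCC=C(C)C)[C@@H]1CC(=C(C)C=C1)[C@H]2OC(=O)[C@@H](C)[C@@H]2CC/C(C)=C/B(Cl)Cl
F3 | step 14 | C1-dichloroboryl tetracycle | C=C(CCC=C(C)C)[C@@H]1C[C@]23C(C)=C[C@H]1[C@@H](B(Cl)Cl)[C@]2(C)CC[C@H]1[C@H](C)C(=O)O[C@@H]13
F4 | step 4 | trimethyl{[(5R)-2-methyl-5-(6-methylhepta-1,5-dien-2-yl)cyclohexa-1,3-dien-1-yl]oxy}silane | C=C(CCC=C(C)C)[C@@H]1CC(O[Si](C)(C)C)=C(C)C=C1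
F5 | step 4 | lithium (5R)-2-methyl-5-(6-methylhepta-1,5-dien-2-yl)cyclohexa-1,3-dien-1-olate | C=C(CCC=C(C)C)[C@@H]1CC([O-])=C(C)C=C1.[Li+]
F6 | step 5 | (E)-6-iodo-5-methylhex-5-enoic acid | OC(=O)CCC/C(C)=C/I
F7 | step 11 | trimethyl[(5R)-2-methyl-5-(6-methylhepta-1,5-dien-2-yl)cyclohexa-1,3-dien-1-yl]stannane | C=C(CCC=C(C)C)[C@@H]1CC([Sn](C)(C)C)=C(C)C=C1
F8 | step 11 | tert-butyl (2S,3S,6E)-3-(ethylsulfanylcarbonyl)-2,6-dimethyl-7-(4,4,5,5-tetramethyl-1,3,2-dioxaborolan-2-yl)hept-6-enoate | CCSC(=O)[C@@H](CC/C(C)=C/B1OC(C)(C)C(C)(C)O1)[C@H](C)C(=O)OC(C)(C)C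
F0 | step 13 | none | none
A1 | alternative 1 | 2-methyl-2-(4-oxobutyl)cyclohexane-1,3-dione | CC1(CCCC=O)C(=O)CCCC1=O
A2 | alternative 1 | cis-fused bicyclic hydroxy diketone | O[C@@]12CCCC(=O)[C@]1(C)CCCC2=O
A3 | alternative 2 | (4E)-1,10-epoxygermacr-4-en-12,6-olide (11S, trans-epoxide) | C/C1=C\[C@H]2OC(=O)[C@@H](C)[C@@H]2CC[C@@]3(C)O[C@@H]3CC1
A4 | alternative 2 | 1β-hydroxyeudesm-3-en-12,6α-olide (11S) | CC1=CC[C@@H](O)[C@]2(C)CC[C@H]3[C@H](C)C(=O)O[C@@H]3[C@@H]12
A5 | alternative 3 | 4-methyl-4-cyclohexenylcyclobut-2-enone carrying the lactone (either epimer at the cyclobutenone carbon) | CC1=C(C2(C)C=CC2=O)[C@H]3OC(=O)[C@@H](C)[C@@H]3CC1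
A6 | alternative 3 | 1-oxoeudesma-2,4-dien-12,6-olide | CC1=C2[C@H]3OC(=O)[C@@H](C)[C@@H]3CC[C@@]2(C)C(=O)C=C1
A7 | alternative 3 | myrcene | C=CC(=C)CCC=C(C)C
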